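No rate constant is needed for the next charge: the earlier runs can be counted.

the same everywhere: substrate 0.050 M
- south: reagent 0.018 M (fed, over 6.0 min); run made earlier; the fed solution adds 0.20 times the starting volume
- north-west: reagent 0.070 M (fed, over 6.0 min); run made earlier; the fed solution adds 0.20 times the starting volume
- flask: reagent 0.0350 M (fed, over 6.0 min); the fed solution adds 0.20 times the starting volume; time 2.5 d

| run | time / h | substrate / % | target / % |
|---|---|---|---|
| south | 2.50 | 65.9 | 33.4 |
| south | 8.00 | 64.1 | 36.1 |
| south | 12.0 | 63.7 | 34.8 |
| south | 20.0 | 63.7 | 34.6 |
| south | 30.0 | 65.0 | 35.5 |
| south | 40.0 | 65.7 | 32.5 |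
| north-west | 6.00 | 0 | 67.1 |
| north-west | 12.0 | 0.6 | 66.9 |
| north-west | 20.0 | 0 | 68.5 |
| north-west | 25.0 | 0 | 68.2 |
| north-west | 30.0 | 0 | 67.1 |
| north-west | 40.0 | 0.6 | 66.4 |

(scatter of a reading: 1 percentage point)

- every charge counts on the volume at the start, and the solution that is fed holds the whole dose
- the reaction counts as stopped when no species that holds the substrate changes by six tenths of a point or more over the second half of the time

1. the state of affairs at 2.5 d: stopped, and by what, or still going (the reagent has run out first / all of the substrate has reacted / it is still moving)
2. conversion of substrate at 2.5 d
3. amount of target at 2.5 d, in percent of the substrate charged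

1. The south run charges 0.360 equivalents of reagent. Its readings average a substrate loss of 35.3%.

2. The ratio of these is 0.981: the fraction of substrate lost per equivalent of reagent charged, called here the reagent return. It is a reading and carries the scatter.

3. Time looks unpromising as a lever. South substrate reads 65.9% at 2.50 h and 65.7% at 40.0 h, a gap inside the scatter of 1 percentage point.

4. The north-west run warns about the return. At 20.0 h its substrate reads 0%, yet its target reads 68.5%, so target is consumed there too. A return read at a low charge may therefore run high.

5. The flask holds 0.700 equivalents, with less reagent than substrate, so reagent is the limiting reagent. My reckoning gives 68.7% conversion. The decision is to keep the charge as written and expect nothing from waiting.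

The forecast reads: the reagent has run out first, conversion 67%, target 64.5%. Its conversion is lower than my count. Its ground for the stop is that the reaction “stops when reagent is exhausted”.

The result for the flask at 2.5 d: the reagent has run out first, conversion 66.6%, target 64.0%.

substrate + reagent → target (k = 9.70 M⁻¹ min⁻¹); reagent + target → over-reaction product (k = 0.610 M⁻¹ min⁻¹); 2 reagent → homo dimer (k = 0.190 M⁻¹ min⁻¹) At 2.50 d the flask has 0% of its reagent left and 33% of its substrate, and over-reaction product stands at 2.64%. The reagent return of this flask is 0.951, against 0.981 from the south run. The neighbour flask with 0.014 M of reagent holds 0.280 equivalents, so the south return gives it 27.5%, and that neighbour flask reaches a conversion of 27.6%.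

The numbers in the tables stem from a simulated flask for an exercise; scatter was added.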